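**Plan**

- Retrosynthesis: the phenol is unmasked last (MOM ether). The protected lactone is then cut at two bonds at once, the syringyl C1'–CH bond of the arylidene and the ring bond C3–C4, which opens the γ-lactone to a cinnamyl propiolate and an arylboronic acid.
- Enabling feature: the arylidene CH, lactone C3 and the stereocentre C4 are three contiguous carbons, and C2(=O)–O1–C5 completes the five-membered ring. The chain HC≡C3–C2(=O)–O1–C5–C4=CH(aryl) is therefore a 1,6-enyne held together by an ester.
- Forward: 3,4,5-trimethoxycinnamic acid → allylic alcohol → propiolate ester (O1–C2 joined first). In parallel, bromophenol → MOM ether → boronic acid. The halves meet in the rhodium step, where the only ring closes, and acid then frees the phenol.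
- Stereochemistry: syn-arylrhodation places the aryl group cis to the new C3–C4 bond (E alkene). The chiral diene on rhodium selects the alkene face during ring closure and sets C4 as R. No later step touches either element.

Key step: step 6

Assumption: the sense of induction of a bod*-type diene on this substrate class is not known, so the ligand antipode that gives (R)-C4 is fixed in the first runs; both antipodes are accessible.
Assumption: the organorhodium species of step 6 exist only on the catalyst during turnover and are described in the Why line, not numbered.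

**Route**

Step 1
Reactants: 1 (E)-3,4,5-trimethoxycinnamic acid
Product: 2 methyl (E)-3-(3,4,5-trimethoxyphenyl)acrylate
Conditions: MeOH, H2SO4 (cat.), reflux
Reagents that add atoms: methanol CO
Why: Fischer esterification driven by the large excess of methanol; the conjugated E alkene and the aryl methyl ethers are inert to catalytic acid.

Step 2
Reactants: 2 methyl (E)-3-(3,4,5-trimethoxyphenyl)acrylate
Product: 3 (E)-3-(3,4,5-trimethoxyphenyl)prop-2-en-1-ol
Conditions: DIBAL-H (2.5 equiv), CH2Cl2, −78 → 0 °C; aq Rochelle salt
Reagents that add atoms: none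
Why: DIBAL-H 1,2-reduction of an α,β-unsaturated ester at low temperature should stop at the allylic alcohol and leave the styrenyl alkene and its E geometry untouched.

Step 3
Reactants: 3 (E)-3-(3,4,5-trimethoxyphenyl)prop-2-en-1-ol, 4 propiolic acid
Product: 5 (E)-3-(3,4,5-trimethoxyphenyl)allyl propiolate
Conditions: DCC (1.1 equiv), DMAP (5 mol%), CH2Cl2, −20 → 0 °C
Reagents that add atoms: none
Why: Steglich esterification of a primary allylic alcohol, run cold and with little DMAP so that acyl transfer outruns conjugate addition to the activated ynoate.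

Step 4
Reactants: 6 4-bromo-2,6-dimethoxyphenol
Product: 7 5-bromo-1,3-dimethoxy-2-(methoxymethoxy)benzene
Conditions: MOMCl, iPr2NEt, CH2Cl2, 0 °C → rt
Reagents that add atoms: chloromethyl methyl ether COCCl
Why: O-alkylation of the phenol with the highly electrophilic α-chloro ether (MOM acetal formation) should proceed despite the two flanking methoxy groups, and the aryl bromide is inert.

Step 5
Reactants: 7 5-bromo-1,3-dimethoxy-2-(methoxymethoxy)benzene
Product: 10 [3,5-dimethoxy-4-(methoxymethoxy)phenyl]boronic acid, via aryllithium 8 (not isolated), via lithium aryltriisopropoxyborate 9 (not isolated)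
Conditions: n-BuLi, THF, −78 °C; B(OiPr)3, −78 °C → rt; 1 M HCl to pH 5, 0 °C
Reagents that add atoms: triisopropyl borate CC(C)OB(OC(C)C)OC(C)C; water O; n-butyllithium [Li]CCCC (lithium in 8 and 9 only)
Why: Bromine–lithium exchange at −78 °C is faster than MOM-directed ortho-lithiation, the aryllithium is trapped by the borate as its ate complex, and hydrolysis at pH 5 frees the boronic acid without cleaving the MOM acetal (lithiation–borylation).

Step 6
Reactants: 5 (E)-3-(3,4,5-trimethoxyphenyl)allyl propiolate, 10 [3,5-dimethoxy-4-(methoxymethoxy)phenyl]boronic acid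
Product: 11 (R,E)-3-[3,5-dimethoxy-4-(methoxymethoxy)benzylidene]-4-(3,4,5-trimethoxybenzyl)dihydrofuran-2(3H)-one
Conditions: [RhCl(C2H4)2]2 (2.5 mol%), (S,S)-Bn-bod* or its antipode (5.5 mol%), aq KOH (10 mol%), degassed 1,4-dioxane/H2O 10:1, 50 °C; 5 added by syringe pump to 10 (2 equiv)
Reagents that add atoms: none
Why: Proposed new method: boron-to-rhodium transmetallation gives an aryl–Rh(I)(diene) species that adds syn across the propiolate C≡C with the aryl group on the terminal carbon and rhodium on the carbon next to the carbonyl (ynoate polarisation and chelation of the 1,6-enyne both point this way), and the resulting alkenyl–rhodium inserts the tethered E alkene to form C3–C4 and an η3-benzyl–rhodium, which water protonates to the benzylic CH2 while regenerating Rh–OH. The closest known reaction type is the rhodium(I)/chiral diene arylative cyclisation of alkyne-tethered electron-poor alkenes with arylboronic acids, together with rhodium-catalysed cyclisations of ester-tethered 1,6-enynes; new here are a plain styrene acceptor whose benzyl–rhodium is released by protonolysis and a terminal propiolate as the alkyne. The γ-lactone closes in a 5-exo-trig mode by intramolecular carborhodation of the alkene. C4 is the only new stereocentre and is fixed in that insertion, where the C2-symmetric diene on rhodium selects one face of the E alkene; the ligand antipode is chosen so that R results. Syn addition leaves the aryl group cis to the new C3–C4 bond, which is the E alkene of the target. The step needs ring closure to beat alkyne oligomerisation, 1,4-rhodium migration onto the aryl ring and β-hydride elimination; slow addition of 5, the intramolecular 5-exo geometry and the η3-benzyl resting state in a protic medium are relied on for this.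

Step 7
Reactants: 11 (R,E)-3-[3,5-dimethoxy-4-(methoxymethoxy)benzylidene]-4-(3,4,5-trimethoxybenzyl)dihydrofuran-2(3H)-one
Product: 12 (R,E)-3-(4-hydroxy-3,5-dimethoxybenzylidene)-4-(3,4,5-trimethoxybenzyl)dihydrofuran-2(3H)-one
Conditions: 2 M aq HCl, THF, 40 °C
Reagents that add atoms: none
Why: Acid-catalysed acetal hydrolysis removes the MOM group, while the γ-lactone, the aryl methyl ethers and the E alkene tolerate dilute acid and C4 cannot epimerise without base.

**Compound list**

1 | (E)-3,4,5-trimethoxycinnamic acid | COc1cc(/C=C/C(=O)O)cc(OC)c1OC | starting material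
2 | methyl (E)-3-(3,4,5-trimethoxyphenyl)acrylate | COC(=O)/C=C/c1cc(OC)c(OC)c(OC)c1 | intermediate
3 | (E)-3-(3,4,5-trimethoxyphenyl)prop-2-en-1-ol | OC/C=C/c1cc(OC)c(OC)c(OC)c1 | intermediate
4 | propiolic acid | C#CC(=O)O | starting material
5 | (E)-3-(3,4,5-trimethoxyphenyl)allyl propiolate | C#CC(=O)OC/C=C/c1cc(OC)c(OC)c(OC)c1 | intermediate
6 | 4-bromo-2,6-dimethoxyphenol | COc1cc(Br)cc(OC)c1O | starting material
7 | 5-bromo-1,3-dimethoxy-2-(methoxymethoxy)benzene | COCOc1c(OC)cc(Br)cc1OC | intermediate
8 | [3,5-dimethoxy-4-(methoxymethoxy)phenyl]lithium | COCOc1c(OC)cc([Li])cc1OC | intermediate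
9 | lithium [3,5-dimethoxy-4-(methoxymethoxy)phenyl]triisopropoxyborate | COCOc1c(OC)cc([B-](OC(C)C)(OC(C)C)OC(C)C)cc1OC.[Li+] | intermediate
10 | [3,5-dimethoxy-4-(methoxymethoxy)phenyl]boronic acid | COCOc1c(OC)cc(B(O)O)cc1OC | intermediate
11 | (R,E)-3-[3,5-dimethoxy-4-(methoxymethoxy)benzylidene]-4-(3,4,5-trimethoxybenzyl)dihydrofuran-2(3H)-one | COCOc1c(OC)cc(/C=C2/C(=O)OC[C@@H]2Cc2cc(OC)c(OC)c(OC)c2)cc1OC | intermediate
12 | (R,E)-3-(4-hydroxy-3,5-dimethoxybenzylidene)-4-(3,4,5-trimethoxybenzyl)dihydrofuran-2(3H)-one | COc1cc(/C=C2/C(=O)OC[C@@H]2Cc2cc(OC)c(OC)c(OC)c2)cc(OC)c1O | target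

**Step count**

Total steps: 7. Longest linear sequence: 5 steps (1, 2, 3, 6, 7).

**Steps most likely to fail**

1. Step 6 (the proposed new method). Several processes could divert it:
- the aryl–rhodium species may start oligomerisation of the terminal alkyne;
- the alkenyl–rhodium may be protonated or migrate 1,4 onto the aryl ring before the ester reaches the rotamer needed for closure;
- the benzyl–rhodium may lose the β-hydride at C4 and erase the stereocentre;
- the allylic ester may ionise on rhodium;
- the alkene faces may be poorly distinguished, or the basic medium may erode C4 through γ-deprotonation.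

Fallback by known chemistry, setting out from 1 and returning at 11. Hydrogenation of 1 (H2, Pd/C, EtOAc) should give 3-(3,4,5-trimethoxyphenyl)propanoic acid F1. N-acylation of (S)-4-benzyloxazolidin-2-one with it (DCC, DMAP, CH2Cl2) gives (S)-4-benzyl-3-[3-(3,4,5-trimethoxyphenyl)propanoyl]oxazolidin-2-one F2. Evans alkylation (NaHMDS, THF, −78 °C; tert-butyl bromoacetate) on the enolate face away from the auxiliary benzyl group should give tert-butyl (R)-4-[(S)-4-benzyl-2-oxooxazolidin-3-yl]-4-oxo-3-(3,4,5-trimethoxybenzyl)butanoate F3. LiBH4 (THF, 1 equiv MeOH, 0 °C) removes the auxiliary reductively to give tert-butyl (R)-3-(hydroxymethyl)-4-(3,4,5-trimethoxyphenyl)butanoate F4, and acid (p-TsOH cat., toluene, 60 °C) closes it to (R)-4-(3,4,5-trimethoxybenzyl)dihydrofuran-2(3H)-one F5. Aldol addition of F5 (LDA, THF, −78 °C) to 3,5-dimethoxy-4-(methoxymethoxy)benzaldehyde F6 (from commercial syringaldehyde, MOMCl, iPr2NEt) should give the trans aldol (3S,4R)-3-{[3,5-dimethoxy-4-(methoxymethoxy)phenyl](hydroxy)methyl}-4-(3,4,5-trimethoxybenzyl)dihydrofuran-2(3H)-one F7 as carbinol epimers. Mesylation (MsCl, Et3N, CH2Cl2, 0 °C) to [3,5-dimethoxy-4-(methoxymethoxy)phenyl][(3S,4R)-2-oxo-4-(3,4,5-trimethoxybenzyl)tetrahydrofuran-3-yl]methyl methanesulfonate F8 and elimination with DBU should then give the thermodynamically preferred E-arylidene lactone 11.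

2. Step 3. Conjugate addition of DMAP or carboxylate to the activated propiolic acid, followed by oligomerisation, may outrun acylation of the alcohol.

Fallback setting out from 3 and returning at 5. Esterification of 3 with 3-(trimethylsilyl)propiolic acid (DCC, DMAP, CH2Cl2, 0 °C), whose silicon-capped alkyne is far less prone to conjugate addition, should give (E)-3-(3,4,5-trimethoxyphenyl)allyl 3-(trimethylsilyl)propiolate F9. C-desilylation under buffered fluoride (TBAF, AcOH, THF, −20 °C) then gives 5.

3. Step 5. The electron-rich arylboron species may protodeboronate on acidification, or the MOM acetal may be lost during work-up and isolation of the free boronic acid.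

Fallback setting out from 7 and returning at 10. Miyaura borylation (B2pin2, PdCl2(dppf), KOAc, dioxane, 80 °C) avoids organolithium and acid altogether and should give 2-[3,5-dimethoxy-4-(methoxymethoxy)phenyl]-4,4,5,5-tetramethyl-1,3,2-dioxaborolane F10, which can be purified on silica. Oxidative cleavage of the pinacol ester (NaIO4, NH4OAc, acetone/H2O, rt) then gives 10.

**Further compounds**

F1 | step 6 | 3-(3,4,5-trimethoxyphenyl)propanoic acid | COc1cc(CCC(=O)O)cc(OC)c1OC
F2 | step 6 | (S)-4-benzyl-3-[3-(3,4,5-trimethoxyphenyl)propanoyl]oxazolidin-2-one | COc1cc(CCC(=O)N2[C@@H](Cc3ccccc3)COC2=O)cc(OC)c1OC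
F3 | step 6 | tert-butyl (R)-4-[(S)-4-benzyl-2-oxooxazolidin-3-yl]-4-oxo-3-(3,4,5-trimethoxybenzyl)butanoate | CC(C)(C)OC(=O)C[C@@H](Cc1cc(OC)c(OC)c(OC)c1)C(=O)N1[C@@H](Cc2ccccc2)COC1=O
F4 | step 6 | tert-butyl (R)-3-(hydroxymethyl)-4-(3,4,5-trimethoxyphenyl)butanoate | CC(C)(C)OC(=O)C[C@@H](Cc1cc(OC)c(OC)c(OC)c1)CO
F5 | step 6 | (R)-4-(3,4,5-trimethoxybenzyl)dihydrofuran-2(3H)-one | O=C1OC[C@H](Cc2cc(OC)c(OC)c(OC)c2)C1
F6 | step 6 | 3,5-dimethoxy-4-(methoxymethoxy)benzaldehyde | COCOc1c(OC)cc(C=O)cc1OC
F7 | step 6 | (3S,4R)-3-{[3,5-dimethoxy-4-(methoxymethoxy)phenyl](hydroxy)methyl}-4-(3,4,5-trimethoxybenzyl)dihydrofuran-2(3H)-one (carbinol epimers) | O=C1OC[C@H](Cc2cc(OC)c(OC)c(OC)c2)[C@H]1C(O)c1cc(OC)c(OCOC)c(OC)c1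
F8 | step 6 | [3,5-dimethoxy-4-(methoxymethoxy)phenyl][(3S,4R)-2-oxo-4-(3,4,5-trimethoxybenzyl)tetrahydrofuran-3-yl]methyl methanesulfonate (carbinol epimers) | O=C1OC[C@H](Cc2cc(OC)c(OC)c(OC)c2)[C@H]1C(OS(C)(=O)=O)c1cc(OC)c(OCOC)c(OC)c1
F9 | step 3 | (E)-3-(3,4,5-trimethoxyphenyl)allyl 3-(trimethylsilyl)propiolate | C[Si](C)(C)C#CC(=O)OC/C=C/c1cc(OC)c(OC)c(OC)c1
F10 | step 5 | 2-[3,5-dimethoxy-4-(methoxymethoxy)phenyl]-4,4,5,5-tetramethyl-1,3,2-dioxaborolane | COCOc1c(OC)cc(B2OC(C)(C)C(C)(C)O2)cc1OC
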